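**Strategy.** The cyclohexane ring is numbered C1 (tertiary carbinol), C2 (side-chain carbon), C3 (gem-dimethyl carbon), C4 (secondary carbinol), C5, C6. Everything rests on closing the C3–C4 bond last: the quaternary gem-dimethyl carbon beside a carbinol is read as a tertiary radical (isopropenyl plus H·) adding to a nitrile. One iron-hydride HAT cyclization thus builds the ring and the quaternary carbon at once and leaves a ketone for reduction to the axial alcohol. Its precursor is an open-chain γ-hydroxy nitrile carrying an isopropenyl group, assembled from (R)-linalool (whole side chain and its carbinol), a Sharpless epoxide opened by isopropenylmagnesium bromide (C1, C2), acetonitrile and umbelliferone.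

Key step: step 10

Remark: (R)-(−)-linalool is taken as enantiomerically pure commercial material; ring atoms are called C1 to C6 as in the strategy paragraph.

Step 1
Reactants: 1 (R)-(−)-linalool
Product: 3 (3R)-3,7-dimethyloct-6-ene-1,3-diol, via alkylborane 2 (not isolated)
Conditions: 9-BBN (2.2 equiv), THF, 0 °C to rt; then NaOH, H2O2, H2O, 0 °C
Reagents that add atoms: hydrogen peroxide, OO
Why: Hydroboration–oxidation: the bulky dialkylborane adds anti-Markovnikov to the monosubstituted vinyl group far faster than to the trisubstituted alkene, and the carbinol stereocenter of 1 is not involved.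

Step 2
Reactants: 3 (3R)-3,7-dimethyloct-6-ene-1,3-diol
Product: 4 (4R)-2,2,4-trimethyl-4-(4-methylpent-3-en-1-yl)-1,3-dioxane
Conditions: Me2C(OMe)2, PPTS (cat.), CH2Cl2, rt
Reagents that add atoms: 2,2-dimethoxypropane, COC(C)(C)OC
Why: Acid-catalysed transacetalisation should tie the primary and the tertiary hydroxyl into a six-membered acetonide, which masks both until step 11.

Step 3
Reactants: 4 (4R)-2,2,4-trimethyl-4-(4-methylpent-3-en-1-yl)-1,3-dioxane
Product: 6 3-[(4R)-2,2,4-trimethyl-1,3-dioxan-4-yl]propanal, via ozonide 5 (not isolated)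
Conditions: O3, CH2Cl2, −78 °C; then Me2S, −78 °C to rt
Reagents that add atoms: ozone, [O-][O+]=O
Why: Ozonolysis with reductive work-up cleaves the only alkene and should give the aldehyde, the isopropylidene carbon leaving as acetone.

Step 4
Reactants: 6 3-[(4R)-2,2,4-trimethyl-1,3-dioxan-4-yl]propanal; 7 methyl 2-[bis(2,2,2-trifluoroethoxy)phosphoryl]propanoate
Product: 8 methyl (2Z)-2-methyl-5-[(4R)-2,2,4-trimethyl-1,3-dioxan-4-yl]pent-2-enoate
Conditions: KN(SiMe3)2, 18-crown-6, THF, −78 °C
Reagents that add atoms: none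
Why: Still–Gennari variant of the Horner–Wadsworth–Emmons olefination: the electron-poor bis(trifluoroethyl) phosphonate with a sequestered potassium ion eliminates under kinetic control and should give the (Z)-trisubstituted enoate.

Step 5
Reactants: 8 methyl (2Z)-2-methyl-5-[(4R)-2,2,4-trimethyl-1,3-dioxan-4-yl]pent-2-enoate
Product: 9 (2Z)-2-methyl-5-[(4R)-2,2,4-trimethyl-1,3-dioxan-4-yl]pent-2-en-1-ol
Conditions: i-Bu2AlH (2.5 equiv), CH2Cl2, −78 °C; then aq. potassium sodium tartrate
Reagents that add atoms: none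
Why: 1,2-Reduction of the unsaturated ester by the aluminium hydride should give the (Z)-allylic alcohol without change of alkene geometry or loss of the acetonide.

Step 6
Reactants: 9 (2Z)-2-methyl-5-[(4R)-2,2,4-trimethyl-1,3-dioxan-4-yl]pent-2-en-1-ol
Product: 10 [(2S,3R)-2-methyl-3-{2-[(4R)-2,2,4-trimethyl-1,3-dioxan-4-yl]ethyl}oxiran-2-yl]methanol
Conditions: Ti(OiPr)4 (10 mol %), L-(+)-diethyl tartrate (12 mol %), t-BuOOH, 4 Å molecular sieves, CH2Cl2, −20 °C
Reagents that add atoms: tert-butyl hydroperoxide, CC(C)(C)OO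
Why: Sharpless asymmetric epoxidation: the titanium L-(+)-tartrate complex delivers oxygen to one face of the allylic alcohol under reagent control, which for this (Z)-2-methylalk-2-en-1-ol should give the (2S,3R)-epoxy alcohol and fixes ring C1 directly and ring C2 after the inversion of step 7.

Step 7
Reactants: 10 [(2S,3R)-2-methyl-3-{2-[(4R)-2,2,4-trimethyl-1,3-dioxan-4-yl]ethyl}oxiran-2-yl]methanol; 11 isopropenylmagnesium bromide
Product: 12 (2R,3R)-2-methyl-3-(prop-1-en-2-yl)-5-[(4R)-2,2,4-trimethyl-1,3-dioxan-4-yl]pentane-1,2-diol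
Conditions: CuI (15 mol %), THF, −30 to 0 °C; then aq. NH4Cl
Reagents that add atoms: none
Why: Copper-catalysed Grignard opening of a 2,3-epoxy alcohol: the methyl-bearing epoxide carbon is quaternary, so the isopropenyl group should enter at the other carbon by SN2 with inversion, which sets ring C2 relative to the untouched tertiary carbinol C1.

Step 8
Reactants: 12 (2R,3R)-2-methyl-3-(prop-1-en-2-yl)-5-[(4R)-2,2,4-trimethyl-1,3-dioxan-4-yl]pentane-1,2-diol
Product: 13 (2R,3R)-2-hydroxy-2-methyl-3-(prop-1-en-2-yl)-5-[(4R)-2,2,4-trimethyl-1,3-dioxan-4-yl]pentyl 4-methylbenzenesulfonate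
Conditions: TsCl, Et3N, DMAP (cat.), CH2Cl2, 0 °C to rt
Reagents that add atoms: 4-methylbenzenesulfonyl chloride, Cc1ccc(cc1)S(Cl)(=O)=O
Why: Selective sulfonylation: only the primary hydroxyl of the primary/tertiary 1,2-diol should react with the sulfonyl chloride under amine base.

Step 9
Reactants: 13 (2R,3R)-2-hydroxy-2-methyl-3-(prop-1-en-2-yl)-5-[(4R)-2,2,4-trimethyl-1,3-dioxan-4-yl]pentyl 4-methylbenzenesulfonate; 14 acetonitrile
Product: 16 (4S,5R)-4-hydroxy-4,6-dimethyl-5-{2-[(4R)-2,2,4-trimethyl-1,3-dioxan-4-yl]ethyl}hept-6-enenitrile, via epoxide 15 (not isolated)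
Conditions: 14 (3.5 equiv), n-BuLi (3.2 equiv), THF, −78 °C; then 13, −78 °C to rt; then H2O
Reagents that add atoms: none
Why: The tertiary alkoxide should displace the tosylate to the terminal epoxide, which lithiated acetonitrile opens at its CH2 carbon (SN2 epoxide opening), so that the carbinol center C1 is retained and ring carbons C5 and C4 arrive as a propionitrile arm.

Step 10
Reactants: 16 (4S,5R)-4-hydroxy-4,6-dimethyl-5-{2-[(4R)-2,2,4-trimethyl-1,3-dioxan-4-yl]ethyl}hept-6-enenitrile
Product: 18 (3R,4S)-4-hydroxy-2,2,4-trimethyl-3-{2-[(4R)-2,2,4-trimethyl-1,3-dioxan-4-yl]ethyl}cyclohexan-1-one, via ketimine 17 (not isolated)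
Conditions: Fe(acac)3 (30 mol %), PhSiH3 (2.5 equiv), EtOH, 60 °C, argon; then aq. citric acid, rt
Reagents that add atoms: water, O
Why: A trivalent iron hydride formed from Fe(acac)3 and PhSiH3 in EtOH transfers a hydrogen atom to the CH2 terminus of the isopropenyl group (Markovnikov HAT) and gives the tertiary radical at the future gem-dimethyl carbon C3. This nucleophilic radical adds to the nitrile carbon C4 in a 6-exo-dig closure, the only ring formed, and the iminyl radical is reduced and protonated to ketimine 17, which mild aqueous acid hydrolyses to the ketone. The closest known reaction type is the iron-catalysed HAT radical cyclization of alkene-tethered nitriles (and of alkene-tethered ketones) to cyclic ketones and alcohols, including closures that form quaternary carbons. No new stereocenter arises, because C3 carries two methyl groups and C4 becomes a carbonyl carbon, while C1 and C2 are not touched (C2 is separated from the new ketone by the quaternary C3 and cannot epimerise). The step needs the cyclization to outrun simple reduction of the radical and a 1,5-hydrogen shift from the carbon next to the nitrile; the quaternary carbinol C1 and the branched C2 in the tether (Thorpe–Ingold effect) favour the folded conformer, and the molecule holds no second alkene or other radical acceptor.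

Step 11
Reactants: 18 (3R,4S)-4-hydroxy-2,2,4-trimethyl-3-{2-[(4R)-2,2,4-trimethyl-1,3-dioxan-4-yl]ethyl}cyclohexan-1-one
Product: 20 (1S,2R,4S)-2-[(3R)-3,5-dihydroxy-3-methylpentyl]-1,3,3-trimethylcyclohexane-1,4-diol, via acetonide diol 19 (not isolated)
Conditions: LiBH(s-Bu)3, THF, −78 °C; then 1 M aq. HCl, MeOH, rt
Reagents that add atoms: none
Why: Substrate-controlled ketone reduction: the bulky trialkylborohydride should attack the ketone beside the gem-dimethyl carbon along the equatorial trajectory of the chair with the side chain equatorial (as in 4,4-dimethyl-3-keto terpenoids) and give the axial C4 alcohol trans to the side chain, after which the acidic work-up hydrolyses the acetonide.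

Step 12
Reactants: 20 (1S,2R,4S)-2-[(3R)-3,5-dihydroxy-3-methylpentyl]-1,3,3-trimethylcyclohexane-1,4-diol; 21 umbelliferone
Product: 22 7-{[(3R)-5-[(1R,2S,5S)-2,5-dihydroxy-2,6,6-trimethylcyclohexyl]-3-hydroxy-3-methylpentyl]oxy}-2H-chromen-2-one (CNP0210598.2)
Conditions: PPh3, DIAD, THF, 0 °C to rt
Reagents that add atoms: none
Why: Mitsunobu etherification: only the unhindered primary alcohol should be activated and displaced by the acidic phenol, while the neopentyl secondary and the two tertiary hydroxyls stay untouched.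

**Compound list**

1 | (R)-(−)-linalool, (3R)-3,7-dimethylocta-1,6-dien-3-ol | C=C[C@](C)(O)CCC=C(C)C | starting material
2 | 9-[(3S)-3-hydroxy-3,7-dimethyloct-6-en-1-yl]-9-borabicyclo[3.3.1]nonane (same spatial arrangement as 1; descriptor changes by priority only) | B1(CC[C@](C)(O)CCC=C(C)C)C2CCCC1CCC2 | intermediate (not isolated)
3 | (3R)-3,7-dimethyloct-6-ene-1,3-diol | OCC[C@](C)(O)CCC=C(C)C | intermediate
4 | (4R)-2,2,4-trimethyl-4-(4-methylpent-3-en-1-yl)-1,3-dioxane | CC1(C)OCC[C@@](C)(CCC=C(C)C)O1 | intermediate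
5 | (4R)-4-[2-(5,5-dimethyl-1,2,4-trioxolan-3-yl)ethyl]-2,2,4-trimethyl-1,3-dioxane | CC1(C)OCC[C@@](C)(CCC2OOC(C)(C)O2)O1 | intermediate (not isolated)
6 | 3-[(4R)-2,2,4-trimethyl-1,3-dioxan-4-yl]propanal | CC1(C)OCC[C@@](C)(CCC=O)O1 | intermediate
7 | methyl 2-[bis(2,2,2-trifluoroethoxy)phosphoryl]propanoate | COC(=O)C(C)P(=O)(OCC(F)(F)F)OCC(F)(F)F | starting material
8 | methyl (2Z)-2-methyl-5-[(4R)-2,2,4-trimethyl-1,3-dioxan-4-yl]pent-2-enoate | CC1(C)OCC[C@@](C)(CC/C=C(/C)C(=O)OC)O1 | intermediate
9 | (2Z)-2-methyl-5-[(4R)-2,2,4-trimethyl-1,3-dioxan-4-yl]pent-2-en-1-ol | CC1(C)OCC[C@@](C)(CC/C=C(/C)CO)O1 | intermediate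
10 | [(2S,3R)-2-methyl-3-{2-[(4R)-2,2,4-trimethyl-1,3-dioxan-4-yl]ethyl}oxiran-2-yl]methanol | CC1(C)OCC[C@@](C)(CC[C@H]2O[C@@]2(C)CO)O1 | intermediate
11 | isopropenylmagnesium bromide (prop-1-en-2-ylmagnesium bromide) | CC(=C)[Mg]Br | starting material
12 | (2R,3R)-2-methyl-3-(prop-1-en-2-yl)-5-[(4R)-2,2,4-trimethyl-1,3-dioxan-4-yl]pentane-1,2-diol | CC1(C)OCC[C@@](C)(CC[C@H](C(C)=C)[C@@](C)(O)CO)O1 | intermediate
13 | (2R,3R)-2-hydroxy-2-methyl-3-(prop-1-en-2-yl)-5-[(4R)-2,2,4-trimethyl-1,3-dioxan-4-yl]pentyl 4-methylbenzenesulfonate | CC1(C)OCC[C@@](C)(CC[C@H](C(C)=C)[C@@](C)(O)COS(=O)(=O)c2ccc(C)cc2)O1 | intermediate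
14 | acetonitrile | CC#N | starting material
15 | (4R)-2,2,4-trimethyl-4-{(3R)-4-methyl-3-[(2R)-2-methyloxiran-2-yl]pent-4-en-1-yl}-1,3-dioxane | CC1(C)OCC[C@@](C)(CC[C@H](C(C)=C)[C@]2(C)CO2)O1 | intermediate (not isolated)
16 | (4S,5R)-4-hydroxy-4,6-dimethyl-5-{2-[(4R)-2,2,4-trimethyl-1,3-dioxan-4-yl]ethyl}hept-6-enenitrile | CC1(C)OCC[C@@](C)(CC[C@H](C(C)=C)[C@@](C)(O)CCC#N)O1 | intermediate
17 | (1S,2R)-4-imino-1,3,3-trimethyl-2-{2-[(4R)-2,2,4-trimethyl-1,3-dioxan-4-yl]ethyl}cyclohexan-1-ol | CC1(C)OCC[C@@](C)(CC[C@@H]2C(C)(C)C(=N)CC[C@]2(C)O)O1 | intermediate (not isolated)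
18 | (3R,4S)-4-hydroxy-2,2,4-trimethyl-3-{2-[(4R)-2,2,4-trimethyl-1,3-dioxan-4-yl]ethyl}cyclohexan-1-one | CC1(C)OCC[C@@](C)(CC[C@@H]2C(C)(C)C(=O)CC[C@]2(C)O)O1 | intermediate
19 | (1S,2R,4S)-1,3,3-trimethyl-2-{2-[(4R)-2,2,4-trimethyl-1,3-dioxan-4-yl]ethyl}cyclohexane-1,4-diol | CC1(C)OCC[C@@](C)(CC[C@@H]2C(C)(C)[C@@H](O)CC[C@]2(C)O)O1 | intermediate (not isolated)
20 | (1S,2R,4S)-2-[(3R)-3,5-dihydroxy-3-methylpentyl]-1,3,3-trimethylcyclohexane-1,4-diol | OCC[C@](C)(O)CC[C@@H]1C(C)(C)[C@@H](O)CC[C@]1(C)O | intermediate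
21 | umbelliferone (7-hydroxy-2H-chromen-2-one) | Oc1ccc2ccc(=O)oc2c1 | starting material
22 | 7-{[(3R)-5-[(1R,2S,5S)-2,5-dihydroxy-2,6,6-trimethylcyclohexyl]-3-hydroxy-3-methylpentyl]oxy}-2H-chromen-2-one | CC1(C)[C@@H](CC[C@@](C)(O)CCOc2ccc3ccc(=O)oc3c2)[C@@](C)(O)CC[C@@H]1O | target

**Step count and risks**

Total steps: 12. Longest linear sequence: 12 (1 to 22).

Steps most likely to fail:

Step 10. The 6-exo-dig addition of the hindered tertiary radical to the nitrile may be slower than its reduction to an isopropyl group or a 1,5-hydrogen shift from the carbon next to the nitrile, so that the ring does not close. The fallback changes the acceptor to an aldehyde, to which carbon radicals add faster. It sets out from 16. The tertiary hydroxyl is silylated (Et3SiOTf, 2,6-lutidine, CH2Cl2) to the silyloxy nitrile F1, so that the later aldehyde cannot close to a lactol. Reduction with i-Bu2AlH at −78 °C and mild aqueous acid should give the silyloxy aldehyde F2. Fe(acac)3 and PhSiH3 in EtOH at 60 °C should then close the ring by 6-exo-trig radical addition to the aldehyde (a known HAT alkene–aldehyde coupling) to the cyclohexanol F3, expected as both carbinol epimers. Dess–Martin periodinane converges them to the silyloxy ketone F4. The conditions of step 11 (LiBH(s-Bu)3, then aqueous HCl in MeOH, which also removes the silyl ether) bring the sequence back to the route at 20.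

Step 7. SN2 attack of the branched alkenyl copper reagent at the epoxide carbon next to a quaternary center may be sluggish, and Lewis-acid opening at the tertiary carbon or rearrangement of the epoxide by the magnesium salts may compete. The fallback uses a slim sp nucleophile and builds the isopropenyl group afterwards. It sets out from 10. Et2AlC≡CSiMe3 (from LiC≡CSiMe3 and Et2AlCl, toluene, 0 °C) should open the epoxy alcohol at the same carbon with inversion to the silylalkynyl diol F5. K2CO3 in MeOH removes the silyl group to give the ethynyl diol F6. Zirconium-catalysed carboalumination (AlMe3, Cp2ZrCl2, CH2Cl2), which puts the methyl group on the internal alkyne carbon, followed by protonolysis with water, should give the isopropenyl group and return to the route at 12.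

Step 9. Opening of the hindered 2,2-disubstituted epoxide by the cyanomethyl anion may be incomplete, and the tertiary alkoxide may add to the nitrile of the product. The fallback replaces epoxide opening by olefination and conjugate reduction. It sets out from 12. Oxidation of the primary alcohol (SO3·pyridine, DMSO, i-Pr2NEt) should give the hydroxy aldehyde F7. A Wittig reaction with Ph3P=CHCN gives the unsaturated nitrile F8. Conjugate reduction with Mg in MeOH, which leaves the isolated isopropenyl group alone, returns to the route at 16.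

Further compounds
F1 | step 10 | (4S,5R)-4,6-dimethyl-5-{2-[(4R)-2,2,4-trimethyl-1,3-dioxan-4-yl]ethyl}-4-[(triethylsilyl)oxy]hept-6-enenitrile | CC1(C)OCC[C@@](C)(CC[C@H](C(C)=C)[C@@](C)(O[Si](CC)(CC)CC)CCC#N)O1
F2 | step 10 | (4S,5R)-4,6-dimethyl-5-{2-[(4R)-2,2,4-trimethyl-1,3-dioxan-4-yl]ethyl}-4-[(triethylsilyl)oxy]hept-6-enal | CC1(C)OCC[C@@](C)(CC[C@H](C(C)=C)[C@@](C)(O[Si](CC)(CC)CC)CCC=O)O1
F3 | step 10 | (3R,4S)-2,2,4-trimethyl-3-{2-[(4R)-2,2,4-trimethyl-1,3-dioxan-4-yl]ethyl}-4-[(triethylsilyl)oxy]cyclohexan-1-ol (both C1 epimers) | CC1(C)OCC[C@@](C)(CC[C@@H]2C(C)(C)C(O)CC[C@]2(C)O[Si](CC)(CC)CC)O1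
F4 | step 10 | (3R,4S)-2,2,4-trimethyl-3-{2-[(4R)-2,2,4-trimethyl-1,3-dioxan-4-yl]ethyl}-4-[(triethylsilyl)oxy]cyclohexan-1-one | CC1(C)OCC[C@@](C)(CC[C@@H]2C(C)(C)C(=O)CC[C@]2(C)O[Si](CC)(CC)CC)O1
F5 | step 7 | (2R,3R)-2-methyl-5-[(4R)-2,2,4-trimethyl-1,3-dioxan-4-yl]-3-[(trimethylsilyl)ethynyl]pentane-1,2-diol | CC1(C)OCC[C@@](C)(CC[C@H](C#C[Si](C)(C)C)[C@@](C)(O)CO)O1
F6 | step 7 | (2R,3R)-3-ethynyl-2-methyl-5-[(4R)-2,2,4-trimethyl-1,3-dioxan-4-yl]pentane-1,2-diol | CC1(C)OCC[C@@](C)(CC[C@H](C#C)[C@@](C)(O)CO)O1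
F7 | step 9 | (2R,3R)-2-hydroxy-2-methyl-3-(prop-1-en-2-yl)-5-[(4R)-2,2,4-trimethyl-1,3-dioxan-4-yl]pentanal | CC1(C)OCC[C@@](C)(CC[C@H](C(C)=C)[C@@](C)(O)C=O)O1
F8 | step 9 | (2E,4S,5R)-4-hydroxy-4,6-dimethyl-5-{2-[(4R)-2,2,4-trimethyl-1,3-dioxan-4-yl]ethyl}hepta-2,6-dienenitrile | CC1(C)OCC[C@@](C)(CC[C@H](C(C)=C)[C@@](C)(O)/C=C/C#N)O1
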